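Start from the plateau.

| flask | substrate | coupling partner | free catalyst | remark | time |
|---|---|---|---|---|---|
| north-east | 0.10 M | 0.15 M | 1.4 mM | run made earlier |  |
| west | 0.10 M | 0.21 M | 1.4 mM | run made earlier |  |
| south | 0.10 M | 0.33 M | 1.4 mM | run made earlier |  |
| north-west | 0.10 M | 0.15 M | 2.8 mM | run made earlier |  |
| delta | 0.10 M | 0.150 M | 1.4 mM | everything together at the start | 30 min |
| beta | 0.10 M (fed, over 25 min) | 0.150 M | 1.4 mM | all else is in the flask from the start; the feed brings no volume worth counting | 30 min |
| theta | 0.10 M | 0.150 M (fed, over 25 min) | 1.4 mM | all else is in the flask from the start; the feed brings no volume worth counting | 30 min |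
| eta | 0.10 M (fed, over 2.5 min) | 0.150 M | 1.4 mM | all else is in the flask from the start; the feed brings no volume worth counting | 30 min |

- north-east (time / min: target / %): 2.50: 13; 4.00: 20; 6.00: 26; 8.00: 30; 12.0: 35; 20.0: 42; 30.0: 38
- west (time / min: target / %): 2.00: 11; 3.00: 16; 4.00: 22; 6.00: 27; 10.0: 37; 15.0: 40; 25.0: 42
- south (time / min: target / %): 1.33: 12; 4.00: 26; 6.00: 33; 10.0: 39; 15.0: 41; 20.0: 41; 25.0: 43
- north-west (time / min: target / %): 2.00: 22; 6.00: 43; 12.0: 54; 15.0: 54; 25.0: 56

(readings scatter by 2 percentage points)

- which flask leads in amount of target, in percent of the substrate charged ("all alike" within 1.5 percentage points) (delta / beta / theta / eta / all alike)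
- how much target is there at the end, in percent of the substrate charged: delta
- how much target is there at the end, in percent of the substrate charged: beta
- how much target is there at the end, in percent of the substrate charged: theta
- how much target is there at the end, in percent of the substrate charged: eta

- a species is counted by the substrate in it: one side product counts as two
- steps that have been proposed: catalyst intermediate A <-> released group + catalyst intermediate B; coupling partner + free catalyst <-> catalyst intermediate A; released group -> by-product carried off; substrate + target -> side product; substrate + catalyst intermediate B -> catalyst intermediate C; 2 catalyst intermediate B <-> resting dimer; catalyst intermediate C -> free catalyst + target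

**The quantity.** In the north-east, west and south runs target flattens near 41.0% of the substrate charged, at each partner charge from 0.15 M to 0.33 M. We write target made as aS and target lost as bST, with S and T in fractions of the charge. A substrate lost to the side step takes a target with it, so of the substrate consumed at level T the net share becoming target is (Tc − T)/(Tc + T). Here Tc = a/b is the break-even level, a selectivity factor, and S cancels from it. Replacing the rising curve by its mean, taken as half of the plateau, gives 49.0%. That mean is crude: with this Tc the exact integral of the net share asks for 137% of the charge to reach that plateau, so Tc is an effective figure, to be used through the same mean. As a check, with a taken as proportional to catalyst, we double it for the north-west run with twice the catalyst, which gives a plateau of 55.7%, and the last readings there average 54.7%.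

**Slow motion.** In the first instants of delta, which has the charges of the north-east run, T is small; that run's reading of 13% at 2.50 min gives 0.0520 /min for a, read where the net share is already 58.1%. By 6.00 min the north-east run reads 26%, and at that level the net share has dropped to 30.7%. At the end the curve lies flat, so we commit to 41.0% for delta and, with its short feed, for eta. Theta we put a little below that.

**Slow feed.** We take substrate to disappear with the mean constant 0.0738 /min, a rough figure. Fed over 25 min, that reckons 31.6% of the substrate left in beta at 30 min. The same Tc on the rest gives 33.5% of target.

**The result.** The forecast gives delta 41%, beta 36%, theta 36% and eta 40.5%, holding that “feeding substrate slowly buys no selectivity”, and for beta it stands higher than our figure. The flasks give delta 41.5%, beta 27.1%, theta 37.4% and eta 39.2%, with delta leading.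

    catalyst intermediate A ⇌ released group + catalyst intermediate B (K = 0.110 M, k = 0.488 /s)
    coupling partner + free catalyst ⇌ catalyst intermediate A (K = 16.0 /M, k = 2.78 /M/s)
    released group → by-product carried off (k = 0.00329 /s)
    substrate + target → side product (k = 0.0266 /M/s)
    substrate + catalyst intermediate B → catalyst intermediate C (k = 4.10 /M/s)
    2 catalyst intermediate B ⇌ resting dimer (K = 7390 /M, k = 2.52 /M/s)
    catalyst intermediate C → free catalyst + target (k = 0.278 /s)

**Same reckoning.** Beta is where we part from the flask: it holds 24% of its substrate at 30.0 min, and its 27.1% of target is lower than our 33.5%. Left for 300 min it reaches 32.7%, and that plateau read as before gives a Tc of 32.2%, lower than the 50.2% from delta's 41.5% at that same time. For a neighbour of delta with 3.50 mM of free catalyst, Tc scales to 122%, which gives a plateau of 60.3%, and that neighbour holds 59.6% of target at 30.0 min.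

The earlier runs and the new flask stem from a simulated flask on assumed constants, noise included.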